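## Retrosynthetic overview

1. Target 9 ⇐ acetonide 8 ⇐ alkene 6: the C17–O bond comes from anti-Markovnikov hydration of the 8(17)-methylene (new photocatalytic step, sets C8); the acetonide is hydrolysed in the same pot.
2. 6 ⇐ 5: SN2' hydride displacement of the C14 acetate removes O14 and moves the alkene into the lactone ring (C13=C14 butenolide).
3. 5 ⇐ 3 ⇐ 1: 14-O-acetate on the 3,19-acetonide of andrographolide.
4. Ring order: rings A and B and the lactone are taken intact from andrographolide. The only ring made is the temporary 1,3-dioxane (step 1), opened again in step 4.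

Assumption: andrographolide, sold in bulk as a plant isolate, is taken as the cheap commercial starting material; it supplies five of the six stereocentres of the target. Labdane numbering (C1–C20) is used in all names.

## Route

Step 1
Reactants: 1 andrographolide; 2 2,2-dimethoxypropane
Product: 3 3,19-O-isopropylideneandrographolide (1,3-dioxane across O3 and O19; 14S-OH free; all stereocentres as in 1)
Conditions: 2,2-dimethoxypropane (3 equiv), pyridinium p-toluenesulfonate (5 mol%), toluene/DMSO 10:1, 80 °C, 1 h
Reagents that add atoms: 2,2-dimethoxypropane, COC(C)(C)OC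
Why: Acid-catalysed transketalisation (acetonide formation) selects the 1,3-diol at C3/C19, which closes a chair 1,3-dioxane, while the lone allylic 14-OH cannot form a cyclic ketal; no stereocentre is touched.

Step 2
Reactants: 3 3,19-O-isopropylideneandrographolide; 4 acetic anhydride
Product: 5 14-O-acetyl-3,19-O-isopropylideneandrographolide (14S acetate; 12E alkene kept)
Conditions: Ac2O (neat), 140 °C, 1 h
Reagents that add atoms: acetic anhydride, CC(=O)OC(C)=O
Why: Thermal O-acetylation (acyl transfer) of the only free hydroxyl, run without amine base so that 1,4-elimination to the 11,12-diene is not promoted; C14 keeps its configuration.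

Step 3
Reactants: 5 14-O-acetyl-3,19-O-isopropylideneandrographolide
Product: 6 14-deoxy-3,19-O-isopropylideneandrographolide (C11–C12 saturated, C13=C14 endocyclic butenolide, 8(17)-methylene intact; C3, C4, C5, C9, C10 as in 1)
Conditions: NaBH4 (1.2 equiv), THF/EtOH 4:1, −20 to 0 °C, 1 h; sat. aq NH4Cl
Reagents that add atoms: none
Why: SN2' hydride reduction of a Morita–Baylis–Hillman-type acetate (conjugate addition of hydride at C12, then E1cB loss of acetate from C14) gives the conjugated endocyclic butenolide; the C14 stereocentre is erased on purpose and no new one is formed.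

Step 4
Reactants: 6 14-deoxy-3,19-O-isopropylideneandrographolide; 7 water
Product: 9 target 14-deoxy-17-hydroxyandrographolide, via hydrated acetonide 8 (not isolated)
Conditions: 3,6-di-tert-butyl-9-mesityl-10-phenylacridinium tetrafluoroborate (5 mol%), (PhS)2 (20 mol%), MeCN/H2O 4:1 (0.05 M), 450 nm LEDs, N2, 25 °C, 24 h; then 2 M aq HCl to pH 1, 25 °C, 2 h
Reagents that add atoms: water, O
Why: Proposed new method: the excited acridinium (about +2.1 V vs SCE) oxidises the only electron-rich π bond, the 1,1-dialkyl 8(17)-alkene (about +2.4 V; the uphill electron transfer is drained by fast, irreversible capture of the radical cation by solvent-level water at the unsubstituted C17, which forms the C17–O bond and leaves the tertiary C8 radical), while the butenolide alkene is far too electron-poor to react; PhSH, made from (PhS)2 and recycled by the acridine radical, then gives H• to C8 along the axial trajectory on the face of the C10 methyl, because the torsional preference of tertiary cyclohexyl radicals for axial attack puts CH2OH equatorial and trans to the C9 chain (8S), the sense seen in radical HAT hydrogenations and opposite to what concerted borane delivery anti to the C10 methyl would be expected to give; closest known reaction type: acridinium/thiol photoredox anti-Markovnikov hydration and hydroetherification of styrenes and trisubstituted alkenes, here extended to an unactivated 1,1-dialkyl exocyclic alkene with HAT-controlled diastereoselection; aqueous HCl then hydrolyses the acetonide (acetal hydrolysis), and any C8 epimer is removed at this stage by chromatography.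

## Compound list

1 | andrographolide, (3E,4S)-3-{2-[(1R,4aS,5R,6R,8aS)-6-hydroxy-5-(hydroxymethyl)-5,8a-dimethyl-2-methylidenedecahydronaphthalen-1-yl]ethylidene}-4-hydroxyoxolan-2-one | C[C@]1(CO)[C@H]2CCC(=C)[C@@H](C/C=C3/C(=O)OC[C@H]3O)[C@]2(C)CC[C@H]1O | starting material
2 | 2,2-dimethoxypropane | COC(C)(C)OC | starting material
3 | 3,19-O-isopropylideneandrographolide | C[C@]1(COC(C)(C)O4)[C@H]2CCC(=C)[C@@H](C/C=C3/C(=O)OC[C@H]3O)[C@]2(C)CC[C@H]14 | intermediate
4 | acetic anhydride | CC(=O)OC(C)=O | starting material
5 | 14-O-acetyl-3,19-O-isopropylideneandrographolide | C[C@]1(COC(C)(C)O4)[C@H]2CCC(=C)[C@@H](C/C=C3/C(=O)OC[C@H]3OC(C)=O)[C@]2(C)CC[C@H]14 | intermediate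
6 | 14-deoxy-3,19-O-isopropylideneandrographolide | C[C@]1(COC(C)(C)O4)[C@H]2CCC(=C)[C@@H](CCC3=CCOC3=O)[C@]2(C)CC[C@H]14 | intermediate
7 | water | O | starting material
8 | (8S)-14-deoxy-17-hydroxy-3,19-O-isopropylideneandrographolide (8-H axial on the face of the C10 methyl, CH2OH equatorial) | C[C@]1(COC(C)(C)O4)[C@H]2CC[C@H](CO)[C@@H](CCC3=CCOC3=O)[C@]2(C)CC[C@H]14 | intermediate
9 | 14-deoxy-17-hydroxyandrographolide, 3-{2-[(1R,2S,4aS,5R,6R,8aS)-6-hydroxy-2,5-bis(hydroxymethyl)-5,8a-dimethyldecahydronaphthalen-1-yl]ethyl}furan-2(5H)-one (labdane 3R,4R,5S,8S,9R,10S) | C[C@]1(CO)[C@H]2CC[C@H](CO)[C@@H](CCC3=CCOC3=O)[C@]2(C)CC[C@H]1O | target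

## Step count and risks

Total step count: 4. Longest linear sequence: 4 (fully linear from andrographolide).

The three steps most likely to fail:

**Step 4 (proposed new hydration).** The electron transfer to the acridinium is uphill, thiyl radicals may add to the alkene, the radical cation may lose an allylic proton, and H-atom delivery to C8 may favour the face away from the C10 methyl and give the 8-epimer. The fallback uses known chemistry and puts C8 under thermodynamic control. It sets out from 6 and comes back at 8, after which the acid treatment of step 4 gives 9. Compound 6 is epoxidised with mCPBA (NaHCO3, CH2Cl2, 0 °C; the butenolide is inert) to the 8,17-epoxide F1. BF3·OEt2 (toluene, −40 °C) then effects Meinwald rearrangement to the C17 aldehyde, and catalytic DBU (CH2Cl2, 25 °C) equilibrates it to the equatorial (8S) aldehyde F2. NaBH4 (MeOH, −20 °C) reduces F2 to 8.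

**Step 3 (SN2' hydride reduction).** NaBH4 may over-reduce the product butenolide, attack the lactone, or let alkoxide add at C12. The fallback separates reduction from elimination; it sets out from 3 and comes back at 6. Alcohol 3 is conjugate-reduced with NaBH4/NiCl2·6H2O (MeOH, 0 °C) to the 12,13-dihydro acetonide F3 (C13 epimers, of no consequence). MsCl/Et3N (CH2Cl2, 0 to 25 °C, DBU if needed) then gives the 14-mesylate F4, which undergoes E1cB elimination in the flask to 6. With C12 already saturated, neither SN2' side reactions nor diene formation can occur.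

**Step 2 (acetylation).** Hot Ac2O may cause partial 1,4-elimination to the 11,12-diene or acetonide scrambling. The fallback avoids any C14 ester by a Myers reductive allylic transposition; it sets out from 3 and comes back at 6. Alcohol 3 is treated with PPh3, diethyl azodicarboxylate and 2-nitrobenzenesulfonylhydrazide (THF, −30 °C). Mitsunobu C–N bond formation with inversion gives the allylic N-sulfonylhydrazine F5. On warming to 25 °C it loses the sulfinic acid to give the allylic diazene F6, which expels N2 by a retro-ene shift, placing H on C12 and the alkene at C13=C14, to give 6.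

Further compounds
F1 | step 4 | 8,17-epoxy-14-deoxy-3,19-O-isopropylideneandrographolide (epoxide oxygen on the face opposite the C10 methyl; this C8 configuration is erased in the rearrangement) | C[C@]1(COC(C)(C)O4)[C@H]2CC[C@@]5(CO5)[C@@H](CCC3=CCOC3=O)[C@]2(C)CC[C@H]14
F2 | step 4 | (8S)-14-deoxy-17-oxo-3,19-O-isopropylideneandrographolide (equatorial C17 aldehyde) | C[C@]1(COC(C)(C)O4)[C@H]2CC[C@H](C=O)[C@@H](CCC3=CCOC3=O)[C@]2(C)CC[C@H]14
F3 | step 3 | 12,13-dihydro-3,19-O-isopropylideneandrographolide (C13 epimers) | C[C@]1(COC(C)(C)O4)[C@H]2CCC(=C)[C@@H](CCC3C(=O)OC[C@H]3O)[C@]2(C)CC[C@H]14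
F4 | step 3 | 14-O-methanesulfonyl-12,13-dihydro-3,19-O-isopropylideneandrographolide (C13 epimers) | C[C@]1(COC(C)(C)O4)[C@H]2CCC(=C)[C@@H](CCC3C(=O)OC[C@H]3OS(C)(=O)=O)[C@]2(C)CC[C@H]14
F5 | step 2 | (14R)-14-deoxy-14-[1-(2-nitrobenzenesulfonyl)hydrazinyl]-3,19-O-isopropylideneandrographolide | C[C@]1(COC(C)(C)O4)[C@H]2CCC(=C)[C@@H](C/C=C3/C(=O)OC[C@@H]3N(N)S(=O)(=O)c5ccccc5[N+](=O)[O-])[C@]2(C)CC[C@H]14
F6 | step 2 | (14R)-14-deoxy-14-diazenyl-3,19-O-isopropylideneandrographolide | C[C@]1(COC(C)(C)O4)[C@H]2CCC(=C)[C@@H](C/C=C3/C(=O)OC[C@@H]3N=N)[C@]2(C)CC[C@H]14
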